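**Plan**

1. Numbering (spiro[4.5]decane): ring B is the cyclopentane C1 (CHOH), C2 (CH carrying the tetraenyl arm), C3, C4, spiro C5; ring A is the cyclohexane C6 (C(OH)CH3), C7, C8, C9 (=C(CH3)CHO), C10 (CH carrying the acyloxypropyl chain). TBS = tert-butyldimethylsilyl, TBDPS = tert-butyldiphenylsilyl.
2. Retrosynthesis: the two acyl groups and the enal come off last. The tetraenyl arm is cut at its C2'=C3' alkene (ester aldol–dehydration with a C11 dienal). The C2 acetic ester arm goes back to a glyoxylate condensation on a C1 ketone.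
3. The core is cut at C5–C6 and at C10–chain. With C1 as a ketone, the C6 hydroxyl is β to it across spiro C5 (aldol pattern) and C10 is the β-carbon of the corresponding enone. Conjugate addition of the chain, as its 1-alkenyl form, to a 2-alkylidenecyclopentanone therefore gives the C5 enolate, which closes ring A on a pendant methyl ketone. The alkylidene is cut by Horner–Wadsworth–Emmons olefination into cyclopentanone and a Z enal made from a butenolide.
4. Forward order: the butenolide locks the Z tetrasubstituted alkene; an open-chain keto-dienone on intact ring B follows; ring A and the spiro centre form in one rhodium-catalysed cascade; diimide saturates the new side-chain alkene; then the C2 arm, the C1 carbinol, the tetraene, the acetate, the decanoate and the enal.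
5. Stereochemistry: C10 from the chiral rhodium–BINAP catalyst; C5 and C6 from C10 (rhodium-bridged chair, A(1,3) strain to the Z alkene); C1 by hydride delivery from the C6 hydroxyl; C2 by hydrogenation directed by the C1 hydroxyl; alkene geometries from the lactone ring, syn carboalumination and thermodynamic elimination.

Key step: step 8

Assumption: one enantiomer of BINAP is taken to deliver the alkenyl group to the enone face that gives the (10R) centre; a pilot run shows which one to use.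

**Step 1**
Reactants: 1 4-methylfuran-2(5H)-one
Product: 3 3-bromo-4-methylfuran-2(5H)-one, via dibromolactone 2 (not isolated)
Conditions: Br2, CH2Cl2, 0 °C; then Et3N, 0 °C → rt
Reagents that add atoms: bromine (BrBr)
Why: Bromine addition to the butenolide alkene followed by E1cB loss of HBr (acidic C3 hydrogen, tertiary C4 bromide) is the standard bromination–dehydrobromination route to 3-bromobutenolides, and no stereocentre remains.

**Step 2**
Reactants: 3 3-bromo-4-methylfuran-2(5H)-one; 4 2-ethenyl-2-methyl-1,3-dioxolane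
Product: 6 4-methyl-3-[2-(2-methyl-1,3-dioxolan-2-yl)ethyl]furan-2(5H)-one, via B-alkyl-9-BBN 5 (not isolated)
Conditions: 4, 9-BBN-H, THF, rt; then 3, PdCl2(dppf), AsPh3, Cs2CO3, DMF/THF/H2O, rt → 50 °C
Reagents that add atoms: none
Why: Anti-Markovnikov hydroboration and B-alkyl Suzuki–Miyaura coupling with the α-bromo enoate join the masked 3-oxobutyl arm to C3 of the lactone, whose ring holds the future tetrasubstituted alkene in the cis arrangement.

**Step 3**
Reactants: 6 4-methyl-3-[2-(2-methyl-1,3-dioxolan-2-yl)ethyl]furan-2(5H)-one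
Product: 8 (2Z)-4-(TBDPSO)-N-methoxy-N,3-dimethyl-2-[2-(2-methyl-1,3-dioxolan-2-yl)ethyl]but-2-enamide, via hydroxy Weinreb amide 7 (not isolated)
Conditions: MeNHOMe·HCl, iPrMgCl, THF, −20 → 0 °C; aq. NH4Cl; crude 7: TBDPSCl, imidazole, DMF, 0 °C → rt
Reagents that add atoms: N,O-dimethylhydroxylamine hydrochloride (CNOC.Cl); tert-butyl(chloro)diphenylsilane (CC(C)(C)[Si](Cl)(c1ccccc1)c1ccccc1)
Why: Weinreb aminolysis of the lactone by the magnesium amide opens the ring without touching the alkene geometry, and silylation of the freed primary allylic alcohol at once should prevent re-lactonisation.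

**Step 4**
Reactants: 8 (2Z)-4-(TBDPSO)-N-methoxy-N,3-dimethyl-2-[2-(2-methyl-1,3-dioxolan-2-yl)ethyl]but-2-enamide
Product: 9 (2Z)-4-(TBDPSO)-3-methyl-2-[2-(2-methyl-1,3-dioxolan-2-yl)ethyl]but-2-enal
Conditions: iBu2AlH, THF, −78 °C; aq. KNaC4H4O6
Reagents that add atoms: none
Why: Weinreb amide reduction stops at the chelated hemiaminal, which releases the aldehyde only on work-up, so over-reduction is avoided and the Z geometry is kept.

**Step 5**
Reactants: 10 cyclopentanone
Product: 12 diethyl (2-oxocyclopentyl)phosphonate, via enol phosphate 11 (not isolated)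
Conditions: LiN(iPr)2, THF, −78 °C; ClP(O)(OEt)2; then LiN(iPr)2 (2.2 equiv), −78 → 0 °C; AcOH
Reagents that add atoms: diethyl chlorophosphate (CCOP(=O)(Cl)OCC)
Why: O-phosphorylation of the lithium enolate and base-induced 1,3-phosphorus migration of the vinyl phosphate (anionic phospha-Fries-type rearrangement) give the cyclic β-keto phosphonate.

**Step 6**
Reactants: 9 (2Z)-4-(TBDPSO)-3-methyl-2-[2-(2-methyl-1,3-dioxolan-2-yl)ethyl]but-2-enal; 12 diethyl (2-oxocyclopentyl)phosphonate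
Product: 13 (2E)-2-[(2Z)-4-(TBDPSO)-3-methyl-2-[2-(2-methyl-1,3-dioxolan-2-yl)ethyl]but-2-en-1-ylidene]cyclopentan-1-one
Conditions: NaH, THF, 0 °C; then 9, 0 °C → rt
Reagents that add atoms: none
Why: Horner–Wadsworth–Emmons olefination with the stabilised β-keto phosphonate anion should give the 2-alkylidenecyclopentanone with the new substituent anti to the carbonyl (E), the usual outcome of reversible adduct formation.

**Step 7**
Reactants: 13 (2E)-2-[(2Z)-4-(TBDPSO)-3-methyl-2-[2-(2-methyl-1,3-dioxolan-2-yl)ethyl]but-2-en-1-ylidene]cyclopentan-1-one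
Product: 14 (2E)-2-[(2Z)-4-(TBDPSO)-3-methyl-2-(3-oxobutyl)but-2-en-1-ylidene]cyclopentan-1-one
Conditions: PPTS, acetone/H2O, 40 °C
Reagents that add atoms: water (O)
Why: Mild acid-catalysed ketal hydrolysis unmasks the methyl ketone while the silyl ether and the dienone should survive PPTS.

**Step 8**
Reactants: 14 (2E)-2-[(2Z)-4-(TBDPSO)-3-methyl-2-(3-oxobutyl)but-2-en-1-ylidene]cyclopentan-1-one; 15 tert-butyl(dimethyl){[(2E)-3-(4,4,5,5-tetramethyl-1,3,2-dioxaborolan-2-yl)prop-2-en-1-yl]oxy}silane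
Product: 17 (5R,6S,9Z,10R)-6-hydroxy-6-methyl-10-[(1E)-3-(TBSO)prop-1-en-1-yl]-9-[1-(TBDPSO)propan-2-ylidene]spiro[4.5]decan-1-one, via rhodium enolate 16 (not isolated)
Conditions: [Rh(cod)OH]2 (2.5 mol%), BINAP (6 mol%, enantiomer chosen for the 10R configuration), KOH (0.2 equiv), H2O (5 equiv), dioxane, 60 °C
Reagents that add atoms: none
Why: Transmetallation of the alkenyl group from boron to the BINAP-bound rhodium hydroxide and enantioselective 1,4-insertion of the fixed s-cis enone place the alkenyl group on C10 and give the regiospecific oxa-π-allyl rhodium enolate 16 (nucleophilic at C5), which adds to the pendant methyl ketone at C6 before water protonates it, and hydrolysis of the rhodium aldolate returns the rhodium hydroxide. The closest known reaction type is the rhodium-catalysed conjugate addition of organoboron reagents to keto-enones with aldol cyclisation of the rhodium enolate onto the tethered ketone (Hayashi–Miyaura addition with intramolecular aldol trapping). Ring A closes in a 6-(enolexo)-exo-trig aldol. C10 is set by the BINAP ligand; C5 and C6 follow from C10 through a chair transition state in which rhodium bridges the enolate and ketone oxygens (hydroxyl cis to the C1 carbonyl), the C6 methyl is equatorial and the C10 alkenyl group is axial, because an equatorial group would eclipse the CH2OSi group held syn to C10 by the Z tetrasubstituted alkene (A(1,3) strain). Reversible retro-aldol of the metal aldolate under the mildly basic conditions should funnel any other C5/C6 pair into this chelated, most stable isomer. The step needs 1,4- rather than 1,6-addition, ring closure faster than protonation of the enolate and no base-induced aldol at other positions, which the fully substituted, twisted diene terminus, the small controlled amount of water and the catalytic amount of hydroxide should secure.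

**Step 9**
Reactants: 17 (5R,6S,9Z,10R)-6-hydroxy-6-methyl-10-[(1E)-3-(TBSO)prop-1-en-1-yl]-9-[1-(TBDPSO)propan-2-ylidene]spiro[4.5]decan-1-one
Product: 18 (5R,6S,9Z,10R)-6-hydroxy-6-methyl-10-[3-(TBSO)propyl]-9-[1-(TBDPSO)propan-2-ylidene]spiro[4.5]decan-1-one
Conditions: KO2CN=NCO2K (10 equiv), AcOH (slow addition), MeOH/CH2Cl2, 0 °C → rt
Reagents that add atoms: none
Why: Diimide, generated in the flask by protonation and decarboxylation of the azodicarboxylate salt, transfers two hydrogens in a concerted syn fashion to the unhindered disubstituted alkene, while the tetrasubstituted alkene and the ketone are inert to it and no stereocentre is created or touched.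

**Step 10**
Reactants: 18 (5R,6S,9Z,10R)-6-hydroxy-6-methyl-10-[3-(TBSO)propyl]-9-[1-(TBDPSO)propan-2-ylidene]spiro[4.5]decan-1-one; 19 ethyl glyoxylate
Product: 22 ethyl (2E)-2-[(5R,6S,9Z,10R)-6-hydroxy-6-methyl-1-oxo-10-[3-(TBSO)propyl]-9-[1-(TBDPSO)propan-2-ylidene]spiro[4.5]decan-2-ylidene]acetate, via aldol adduct 20 (not isolated), via mesylate 21 (not isolated)
Conditions: LiN(SiMe3)2 (2.2 equiv), THF, −78 °C; 19 (freshly distilled), −78 °C; AcOH; crude 20: MsCl (1.1 equiv), Et3N, CH2Cl2, −20 °C; then DBU, 0 °C → rt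
Reagents that add atoms: none
Why: Aldol addition of the C2 lithium enolate (the only enolisable position, the C6 alkoxide being a spectator) to the glyoxylate and E1cB elimination of the secondary mesylate should give the E enedione ester, and C2 becomes planar so no facial control is needed here.

**Step 11**
Reactants: 22 ethyl (2E)-2-[(5R,6S,9Z,10R)-6-hydroxy-6-methyl-1-oxo-10-[3-(TBSO)propyl]-9-[1-(TBDPSO)propan-2-ylidene]spiro[4.5]decan-2-ylidene]acetate
Product: 23 ethyl (2E)-2-[(1R,5S,6S,9Z,10R)-1,6-dihydroxy-6-methyl-10-[3-(TBSO)propyl]-9-[1-(TBDPSO)propan-2-ylidene]spiro[4.5]decan-2-ylidene]acetate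
Conditions: Me4NBH(OAc)3, MeCN/AcOH (1:1), −35 → −20 °C; aq. KNaC4H4O6
Reagents that add atoms: none
Why: In this Evans–Saksena reduction the borohydride exchanges an acetate for the C6 hydroxyl and delivers hydride intramolecularly to the C1 carbonyl from the C6 side, which should give the 1,6-anti diol (1R) by 1,2-reduction.

**Step 12**
Reactants: 23 ethyl (2E)-2-[(1R,5S,6S,9Z,10R)-1,6-dihydroxy-6-methyl-10-[3-(TBSO)propyl]-9-[1-(TBDPSO)propan-2-ylidene]spiro[4.5]decan-2-ylidene]acetate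
Product: 24 ethyl 2-[(1R,2R,5S,6S,9Z,10R)-1,6-dihydroxy-6-methyl-10-[3-(TBSO)propyl]-9-[1-(TBDPSO)propan-2-ylidene]spiro[4.5]decan-2-yl]acetate
Conditions: [Rh(nbd)(dppb)]BF4 (5 mol%), H2 (40 bar), CH2Cl2, rt
Reagents that add atoms: none
Why: In this hydroxyl-directed homogeneous hydrogenation the allylic C1 hydroxyl binds the cationic rhodium and H2 adds to the exocyclic alkene from that face, so the C2 hydrogen ends cis to the C1 hydroxyl and the acetic ester arm trans (2R), while the tetrasubstituted alkene is left alone.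

**Step 13**
Reactants: 24 ethyl 2-[(1R,2R,5S,6S,9Z,10R)-1,6-dihydroxy-6-methyl-10-[3-(TBSO)propyl]-9-[1-(TBDPSO)propan-2-ylidene]spiro[4.5]decan-2-yl]acetate
Product: 25 1,6-O-(di-tert-butylsilanediyl) derivative of 24
Conditions: tBu2Si(OTf)2, 2,6-lutidine, CH2Cl2, 0 °C → rt
Reagents that add atoms: di-tert-butylsilyl bis(trifluoromethanesulfonate) (CC(C)(C)[Si](OS(=O)(=O)C(F)(F)F)(OS(=O)(=O)C(F)(F)F)C(C)(C)C)
Why: Silylene protection of the 1,3-diol as a six-membered dioxasilinane masks the secondary and the tertiary hydroxyl in one operation and comes off later with fluoride.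

**Step 14**
Reactants: 26 (2E)-pent-2-en-4-yn-1-ol; 27 1-chloro-3-methylbut-2-ene
Product: 29 (2E,4E)-4,8-dimethylnona-2,4,7-trien-1-ol, via alkenylalane 28 (not isolated)
Conditions: 26, AlMe3 (3 equiv), Cp2ZrCl2 (0.25 equiv), CH2Cl2, 0 °C → rt; then 27, Pd(PPh3)4 (3 mol%), THF, rt; aq. KNaC4H4O6
Reagents that add atoms: trimethylaluminium (C[Al](C)C)
Why: Negishi carboalumination adds methyl and aluminium syn across the terminal alkyne, and palladium-catalysed allylation of the alkenylalane at the unsubstituted end of the prenyl unit proceeds with retention, which fixes the 4E geometry.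

**Step 15**
Reactants: 29 (2E,4E)-4,8-dimethylnona-2,4,7-trien-1-ol
Product: 30 (2E,4E)-4,8-dimethylnona-2,4,7-trienal
Conditions: MnO2 (activated), CH2Cl2, rt
Reagents that add atoms: none
Why: Allylic oxidation with MnO2 converts the primary allylic alcohol to the enal and leaves the other alkenes untouched.

**Step 16**
Reactants: 25 1,6-O-(di-tert-butylsilanediyl) derivative of 24; 30 (2E,4E)-4,8-dimethylnona-2,4,7-trienal
Product: 33 ethyl (2E,4E,6E)-2-[(1R,2R,5S,6S,9Z,10R)-1,6-(di-tert-butylsilanediyldioxy)-6-methyl-10-[3-(TBSO)propyl]-9-[1-(TBDPSO)propan-2-ylidene]spiro[4.5]decan-2-yl]-6,10-dimethylundeca-2,4,6,9-tetraenoate, via lithium aldolate 31 (not isolated), via mesylate 32 (not isolated)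
Conditions: LiN(iPr)2, THF, −78 °C; 30, −78 °C; MsCl, −78 → 0 °C; DBU, rt
Reagents that add atoms: none
Why: Ester-enolate aldol addition to the dienal (1,2-addition) and E1cB elimination of the mesylate should give the conjugated tetraenoate with the ester trans to the dienyl chain (2E), the thermodynamically preferred arrangement in which the C2 ring hydrogen lies in the alkene plane.

**Step 17**
Reactants: 33 the tetraenoate from step 16
Product: 34 (2E,4E,6E)-2-[(1R,2R,5S,6S,9Z,10R)-1,6-(di-tert-butylsilanediyldioxy)-6-methyl-10-[3-(TBSO)propyl]-9-[1-(TBDPSO)propan-2-ylidene]spiro[4.5]decan-2-yl]-6,10-dimethylundeca-2,4,6,9-tetraen-1-ol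
Conditions: iBu2AlH, CH2Cl2, −78 °C; aq. KNaC4H4O6
Reagents that add atoms: none
Why: Hydride 1,2-reduction of the conjugated ester with iBu2AlH gives the primary allylic alcohol and leaves silyl ethers and alkenes alone.

**Step 18**
Reactants: 34 the tetraenol from step 17
Product: 35 acetate of 34
Conditions: Ac2O, pyridine, DMAP (cat.), CH2Cl2, 0 °C
Reagents that add atoms: acetic anhydride (CC(=O)OC(C)=O)
Why: DMAP-catalysed acetylation of the only free hydroxyl installs the allylic acetate.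

**Step 19**
Reactants: 35 acetate of 34
Product: 36 primary alcohol (35 without the TBS group)
Conditions: PPTS, EtOH, rt → 40 °C
Reagents that add atoms: none
Why: Mild acid solvolysis cleaves a primary TBS ether much faster than a TBDPS ether or a di-tert-butylsilylene, so only the chain hydroxyl should be released.

**Step 20**
Reactants: 36 primary alcohol; 37 decanoyl chloride
Product: 38 decanoate of 36
Conditions: pyridine, DMAP (cat.), CH2Cl2, 0 °C
Reagents that add atoms: none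
Why: Acylation of the primary alcohol with the acid chloride under nucleophilic catalysis installs the decanoate.

**Step 21**
Reactants: 38 decanoate of 36
Product: 39 [(2E,4E,6E)-2-[(1R,2R,5S,6S,9Z,10R)-10-[3-(decanoyloxy)propyl]-1,6-dihydroxy-9-(1-hydroxypropan-2-ylidene)-6-methylspiro[4.5]decan-2-yl]-6,10-dimethylundeca-2,4,6,9-tetraen-1-yl] acetate
Conditions: HF·pyridine, pyridine, THF, 0 °C → rt
Reagents that add atoms: none
Why: Fluoride-mediated desilylation with buffered HF·pyridine should remove the TBDPS ether and the silylene without ester cleavage or acyl migration.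

**Step 22**
Reactants: 39 the triol from step 21
Product: 40 [(2E,4E,6E)-2-[(1R,2R,5S,6S,9Z,10R)-10-[3-(decanoyloxy)propyl]-1,6-dihydroxy-6-methyl-9-(1-oxopropan-2-ylidene)spiro[4.5]decan-2-yl]-6,10-dimethylundeca-2,4,6,9-tetraen-1-yl] acetate (target)
Conditions: MnO2 (activated), CH2Cl2, rt, dark
Reagents that add atoms: none
Why: Allylic oxidation with MnO2 touches only the primary allylic alcohol (the secondary and tertiary hydroxyls are not allylic) and should give the Z enal without isomerisation under neutral conditions.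

**Compound list**

1 | 4-methylfuran-2(5H)-one | CC1=CC(=O)OC1 | starting material
2 | 3,4-dibromo-4-methyloxolan-2-one (racemic) | CC1(Br)COC(=O)C1Br | intermediate (not isolated)
3 | 3-bromo-4-methylfuran-2(5H)-one | CC1=C(Br)C(=O)OC1 | intermediate
4 | 2-ethenyl-2-methyl-1,3-dioxolane | C=CC1(C)OCCO1 | starting material
5 | 9-[2-(2-methyl-1,3-dioxolan-2-yl)ethyl]-9-borabicyclo[3.3.1]nonane | CC1(CCB2C3CCCC2CCC3)OCCO1 | intermediate (not isolated)
6 | 4-methyl-3-[2-(2-methyl-1,3-dioxolan-2-yl)ethyl]furan-2(5H)-one | CC1=C(CCC2(C)OCCO2)C(=O)OC1 | intermediate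
7 | (2Z)-4-hydroxy-N-methoxy-N,3-dimethyl-2-[2-(2-methyl-1,3-dioxolan-2-yl)ethyl]but-2-enamide | CON(C)C(=O)/C(CCC1(C)OCCO1)=C(/C)CO | intermediate (not isolated)
8 | (2Z)-4-(TBDPSO)-N-methoxy-N,3-dimethyl-2-[2-(2-methyl-1,3-dioxolan-2-yl)ethyl]but-2-enamide | CON(C)C(=O)/C(CCC1(C)OCCO1)=C(/C)CO[Si](c1ccccc1)(c1ccccc1)C(C)(C)C | intermediate
9 | (2Z)-4-(TBDPSO)-3-methyl-2-[2-(2-methyl-1,3-dioxolan-2-yl)ethyl]but-2-enal | O=C/C(CCC1(C)OCCO1)=C(/C)CO[Si](c1ccccc1)(c1ccccc1)C(C)(C)C | intermediate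
10 | cyclopentanone | O=C1CCCC1 | starting material
11 | cyclopent-1-en-1-yl diethyl phosphate | CCOP(=O)(OCC)OC1=CCCC1 | intermediate (not isolated)
12 | diethyl (2-oxocyclopentyl)phosphonate (racemic) | CCOP(=O)(OCC)C1CCCC1=O | intermediate
13 | (2E)-2-[(2Z)-4-(TBDPSO)-3-methyl-2-[2-(2-methyl-1,3-dioxolan-2-yl)ethyl]but-2-en-1-ylidene]cyclopentan-1-one | O=C1CCC/C1=C\C(CCC2(C)OCCO2)=C(\C)CO[Si](c2ccccc2)(c2ccccc2)C(C)(C)C | intermediate
14 | (2E)-2-[(2Z)-4-(TBDPSO)-3-methyl-2-(3-oxobutyl)but-2-en-1-ylidene]cyclopentan-1-one | O=C1CCC/C1=C\C(CCC(C)=O)=C(\C)CO[Si](c2ccccc2)(c2ccccc2)C(C)(C)C | intermediate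
15 | tert-butyl(dimethyl){[(2E)-3-(4,4,5,5-tetramethyl-1,3,2-dioxaborolan-2-yl)prop-2-en-1-yl]oxy}silane | CC(C)(C)[Si](C)(C)OC/C=C/B1OC(C)(C)C(C)(C)O1 | starting material
16 | monovalent rhodium enolate (O-bound at C1, C1=C5; BINAP ligand on rhodium not drawn) of the (10R) conjugate adduct of 14 and the alkenyl group of 15 | [Rh]OC1=C(CCC1)[C@H](/C=C/CO[Si](C)(C)C(C)(C)C)/C(CCC(C)=O)=C(/C)CO[Si](c1ccccc1)(c1ccccc1)C(C)(C)C | intermediate (not isolated)
17 | (5R,6S,9Z,10R)-6-hydroxy-6-methyl-10-[(1E)-3-(TBSO)prop-1-en-1-yl]-9-[1-(TBDPSO)propan-2-ylidene]spiro[4.5]decan-1-one | CC(C)(C)[Si](C)(C)OC/C=C/[C@@H]1/C(=C(/C)CO[Si](c2ccccc2)(c2ccccc2)C(C)(C)C)CC[C@](C)(O)[C@@]12CCCC2=O | intermediate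
18 | (5R,6S,9Z,10R)-6-hydroxy-6-methyl-10-[3-(TBSO)propyl]-9-[1-(TBDPSO)propan-2-ylidene]spiro[4.5]decan-1-one | CC(C)(C)[Si](C)(C)OCCC[C@@H]1/C(=C(/C)CO[Si](c2ccccc2)(c2ccccc2)C(C)(C)C)CC[C@](C)(O)[C@@]12CCCC2=O | intermediate
19 | ethyl glyoxylate | CCOC(=O)C=O | starting material
20 | ethyl 2-hydroxy-2-[(5R,6S,9Z,10R)-6-hydroxy-6-methyl-1-oxo-10-[3-(TBSO)propyl]-9-[1-(TBDPSO)propan-2-ylidene]spiro[4.5]decan-2-yl]acetate (diastereomer mixture at the two new centres) | CC(C)(C)[Si](C)(C)OCCC[C@@H]1/C(=C(/C)CO[Si](c2ccccc2)(c2ccccc2)C(C)(C)C)CC[C@](C)(O)[C@@]12CCC(C(O)C(=O)OCC)C2=O | intermediate (not isolated)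
21 | methanesulfonate of 20 at the secondary hydroxyl | CC(C)(C)[Si](C)(C)OCCC[C@@H]1/C(=C(/C)CO[Si](c2ccccc2)(c2ccccc2)C(C)(C)C)CC[C@](C)(O)[C@@]12CCC(C(OS(C)(=O)=O)C(=O)OCC)C2=O | intermediate (not isolated)
22 | ethyl (2E)-2-[(5R,6S,9Z,10R)-6-hydroxy-6-methyl-1-oxo-10-[3-(TBSO)propyl]-9-[1-(TBDPSO)propan-2-ylidene]spiro[4.5]decan-2-ylidene]acetate | CC(C)(C)[Si](C)(C)OCCC[C@@H]1/C(=C(/C)CO[Si](c2ccccc2)(c2ccccc2)C(C)(C)C)CC[C@](C)(O)[C@@]12CC/C(=C\C(=O)OCC)C2=O | intermediate
23 | ethyl (2E)-2-[(1R,5S,6S,9Z,10R)-1,6-dihydroxy-6-methyl-10-[3-(TBSO)propyl]-9-[1-(TBDPSO)propan-2-ylidene]spiro[4.5]decan-2-ylidene]acetate | CC(C)(C)[Si](C)(C)OCCC[C@@H]1/C(=C(/C)CO[Si](c2ccccc2)(c2ccccc2)C(C)(C)C)CC[C@](C)(O)[C@@]12CC/C(=C\C(=O)OCC)[C@H]2O | intermediate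
24 | ethyl 2-[(1R,2R,5S,6S,9Z,10R)-1,6-dihydroxy-6-methyl-10-[3-(TBSO)propyl]-9-[1-(TBDPSO)propan-2-ylidene]spiro[4.5]decan-2-yl]acetate | CC(C)(C)[Si](C)(C)OCCC[C@@H]1/C(=C(/C)CO[Si](c2ccccc2)(c2ccccc2)C(C)(C)C)CC[C@](C)(O)[C@@]12CC[C@H](CC(=O)OCC)[C@H]2O | intermediate
25 | 1,6-O-(di-tert-butylsilanediyl) derivative of 24 | CC(C)(C)[Si](C)(C)OCCC[C@@H]1/C(=C(/C)CO[Si](c2ccccc2)(c2ccccc2)C(C)(C)C)CC[C@](C)(O3)[C@@]12CC[C@H](CC(=O)OCC)[C@H]2O[Si]3(C(C)(C)C)C(C)(C)C | intermediate
26 | (2E)-pent-2-en-4-yn-1-ol | OC/C=C/C#C | starting material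
27 | 1-chloro-3-methylbut-2-ene | CC(C)=CCCl | starting material
28 | dimethylaluminium alkoxide of (2E,4E)-5-(dimethylalumanyl)-4-methylpenta-2,4-dien-1-ol | C[Al](C)OC/C=C/C(C)=C/[Al](C)C | intermediate (not isolated)
29 | (2E,4E)-4,8-dimethylnona-2,4,7-trien-1-ol | OC/C=C/C(C)=C/CC=C(C)C | intermediate
30 | (2E,4E)-4,8-dimethylnona-2,4,7-trienal | O=C/C=C/C(C)=C/CC=C(C)C | intermediate
31 | lithium aldolate of 25 and 30 (ethyl 3-lithiooxy-6,10-dimethyl-2-[ring]undeca-4,6,9-trienoate, diastereomer mixture) | CC(C)(C)[Si](C)(C)OCCC[C@@H]1/C(=C(/C)CO[Si](c2ccccc2)(c2ccccc2)C(C)(C)C)CC[C@](C)(O3)[C@@]12CC[C@H](C(C(O[Li])/C=C/C(C)=C/CC=C(C)C)C(=O)OCC)[C@H]2O[Si]3(C(C)(C)C)C(C)(C)C | intermediate (not isolated)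
32 | 3-methanesulfonate corresponding to 31 | CC(C)(C)[Si](C)(C)OCCC[C@@H]1/C(=C(/C)CO[Si](c2ccccc2)(c2ccccc2)C(C)(C)C)CC[C@](C)(O3)[C@@]12CC[C@H](C(C(OS(C)(=O)=O)/C=C/C(C)=C/CC=C(C)C)C(=O)OCC)[C@H]2O[Si]3(C(C)(C)C)C(C)(C)C | intermediate (not isolated)
33 | ethyl (2E,4E,6E)-2-[(1R,2R,5S,6S,9Z,10R)-1,6-(di-tert-butylsilanediyldioxy)-6-methyl-10-[3-(TBSO)propyl]-9-[1-(TBDPSO)propan-2-ylidene]spiro[4.5]decan-2-yl]-6,10-dimethylundeca-2,4,6,9-tetraenoate | CC(C)(C)[Si](C)(C)OCCC[C@@H]1/C(=C(/C)CO[Si](c2ccccc2)(c2ccccc2)C(C)(C)C)CC[C@](C)(O3)[C@@]12CC[C@H](\C(=C/C=C/C(C)=C/CC=C(C)C)C(=O)OCC)[C@H]2O[Si]3(C(C)(C)C)C(C)(C)C | intermediate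
34 | (2E,4E,6E)-tetraen-1-ol corresponding to 33 | CC(C)(C)[Si](C)(C)OCCC[C@@H]1/C(=C(/C)CO[Si](c2ccccc2)(c2ccccc2)C(C)(C)C)CC[C@](C)(O3)[C@@]12CC[C@H](\C(=C/C=C/C(C)=C/CC=C(C)C)CO)[C@H]2O[Si]3(C(C)(C)C)C(C)(C)C | intermediate
35 | acetate of 34 | CC(C)(C)[Si](C)(C)OCCC[C@@H]1/C(=C(/C)CO[Si](c2ccccc2)(c2ccccc2)C(C)(C)C)CC[C@](C)(O3)[C@@]12CC[C@H](\C(=C/C=C/C(C)=C/CC=C(C)C)COC(C)=O)[C@H]2O[Si]3(C(C)(C)C)C(C)(C)C | intermediate
36 | 35 with the chain hydroxyl free (3-hydroxypropyl at C10) | OCCC[C@@H]1/C(=C(/C)CO[Si](c2ccccc2)(c2ccccc2)C(C)(C)C)CC[C@](C)(O3)[C@@]12CC[C@H](\C(=C/C=C/C(C)=C/CC=C(C)C)COC(C)=O)[C@H]2O[Si]3(C(C)(C)C)C(C)(C)C | intermediate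
37 | decanoyl chloride | CCCCCCCCCC(Cl)=O | starting material
38 | decanoate of 36 | CCCCCCCCCC(=O)OCCC[C@@H]1/C(=C(/C)CO[Si](c2ccccc2)(c2ccccc2)C(C)(C)C)CC[C@](C)(O3)[C@@]12CC[C@H](\C(=C/C=C/C(C)=C/CC=C(C)C)COC(C)=O)[C@H]2O[Si]3(C(C)(C)C)C(C)(C)C | intermediate
39 | [(2E,4E,6E)-2-[(1R,2R,5S,6S,9Z,10R)-10-[3-(decanoyloxy)propyl]-1,6-dihydroxy-9-(1-hydroxypropan-2-ylidene)-6-methylspiro[4.5]decan-2-yl]-6,10-dimethylundeca-2,4,6,9-tetraen-1-yl] acetate | CCCCCCCCCC(=O)OCCC[C@@H]1/C(=C(/C)CO)CC[C@](C)(O)[C@@]12CC[C@H](\C(=C/C=C/C(C)=C/CC=C(C)C)COC(C)=O)[C@H]2O | intermediate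
40 | [(2E,4E,6E)-2-[(1R,2R,5S,6S,9Z,10R)-10-[3-(decanoyloxy)propyl]-1,6-dihydroxy-6-methyl-9-(1-oxopropan-2-ylidene)spiro[4.5]decan-2-yl]-6,10-dimethylundeca-2,4,6,9-tetraen-1-yl] acetate | CCCCCCCCCC(=O)OCCC[C@@H]1/C(=C(/C)C=O)CC[C@](C)(O)[C@@]12CC[C@H](\C(=C/C=C/C(C)=C/CC=C(C)C)COC(C)=O)[C@H]2O | target

**Totals**

Total step count: 22. Longest linear sequence: 19 steps (steps 1–4, 6–13, 16–22).

**Steps most likely to fail**

Step 8. Protonation of the rhodium enolate by water may outrun ring closure, and the facial selectivity at C10 may be low at the hindered, α-substituted exocyclic enone. The fallback sets out from 14 and brings the chain in directly as a saturated alkyl group under anhydrous conditions, by copper-catalysed conjugate addition of a dialkylzinc with aldol trapping of the zinc enolate. Two molecules of commercial tert-butyl(3-iodopropoxy)dimethylsilane and Et2Zn (neat, CuI cat., 50 °C, volatiles then removed in vacuo) give bis[3-(TBSO)propyl]zinc F1. Treating 14 with F1, Cu(OTf)2 and O,O'-(1,1'-binaphthalene-2,2'-diyl) N,N-bis(1-phenylethyl)phosphoramidite (Feringa's matched diastereomer, of the enantiomeric series that gives the 10R centre) in toluene at −30 → 0 °C, followed by aq. NH4Cl, should give 18 directly, bypassing 17.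

Step 16. Geometric control may be lost in the elimination, since a bulky ring carbon on the α-position can let the ester end cis to the dienyl chain. The aldolate may also revert. The fallback sets out from 25 and moves the condensation to the aldehyde oxidation level, where the E isomer of a 2-substituted enal is strongly preferred and reached by equilibration. Partial reduction of 25 (iBu2AlH, toluene, −78 °C) gives aldehyde F2, and cyclohexylamine with MgSO4 gives N-cyclohexylimine F3. Wittig directed aldol condensation (LiN(iPr)2, then 30, then buffered aqueous acetic acid) gives enal F4. Luche reduction (NaBH4, CeCl3, MeOH) then gives 34, bypassing 33.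

Step 12. The two hydroxyl groups sit on opposite faces and may compete for the cationic rhodium. Hydrogenation of the ester-conjugated trisubstituted alkene may also be sluggish. Either would erode facial selectivity at C2. The fallback sets out from 22 and reverses the order of the two reductions. Heterogeneous hydrogenation (H2, 1 bar, Pd/C, EtOAc) should add hydrogen to C2 from the face flanked by the C10 hydrogen rather than by the equatorial C6 methyl, giving keto ester F5. Evans–Saksena reduction of F5 (Me4NBH(OAc)3, MeCN/AcOH) returns to 24, bypassing 23.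

**Further compounds**

F1 | step 8 | bis[3-(TBSO)propyl]zinc | CC(C)(C)[Si](C)(C)OCCC[Zn]CCCO[Si](C)(C)C(C)(C)C
F2 | step 16 | 2-[(1R,2R,5S,6S,9Z,10R)-1,6-(di-tert-butylsilanediyldioxy)-6-methyl-10-[3-(TBSO)propyl]-9-[1-(TBDPSO)propan-2-ylidene]spiro[4.5]decan-2-yl]acetaldehyde | CC(C)(C)[Si](C)(C)OCCC[C@@H]1/C(=C(/C)CO[Si](c2ccccc2)(c2ccccc2)C(C)(C)C)CC[C@](C)(O3)[C@@]12CC[C@H](CC=O)[C@H]2O[Si]3(C(C)(C)C)C(C)(C)C
F3 | step 16 | N-cyclohexylimine of F2 | CC(C)(C)[Si](C)(C)OCCC[C@@H]1/C(=C(/C)CO[Si](c2ccccc2)(c2ccccc2)C(C)(C)C)CC[C@](C)(O3)[C@@]12CC[C@H](CC=NC4CCCCC4)[C@H]2O[Si]3(C(C)(C)C)C(C)(C)C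
F4 | step 16 | (2E,4E,6E)-2-[(1R,2R,5S,6S,9Z,10R)-1,6-(di-tert-butylsilanediyldioxy)-6-methyl-10-[3-(TBSO)propyl]-9-[1-(TBDPSO)propan-2-ylidene]spiro[4.5]decan-2-yl]-6,10-dimethylundeca-2,4,6,9-tetraenal | CC(C)(C)[Si](C)(C)OCCC[C@@H]1/C(=C(/C)CO[Si](c2ccccc2)(c2ccccc2)C(C)(C)C)CC[C@](C)(O3)[C@@]12CC[C@H](\C(=C/C=C/C(C)=C/CC=C(C)C)C=O)[C@H]2O[Si]3(C(C)(C)C)C(C)(C)C
F5 | step 12 | ethyl 2-[(2R,5R,6S,9Z,10R)-6-hydroxy-6-methyl-1-oxo-10-[3-(TBSO)propyl]-9-[1-(TBDPSO)propan-2-ylidene]spiro[4.5]decan-2-yl]acetate | CC(C)(C)[Si](C)(C)OCCC[C@@H]1/C(=C(/C)CO[Si](c2ccccc2)(c2ccccc2)C(C)(C)C)CC[C@](C)(O)[C@@]12CC[C@H](CC(=O)OCC)C2=O
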